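The strategy builds the pentasubstituted central benzene ring instead of decorating it. The run C1(OMe)–C2(H)–C3(OH)–C4(CH2Ar), with its 1,3-oxygen pattern, is read as an electron-rich 1,1-dimethoxy-3-silyloxydiene that already carries the C4 benzyl arm. C5(CH2CH2Ph)–C6 is read as an alkyne whose C6 arm is kept at the aroyl oxidation level, so that it activates and polarises the triple bond. A single thermal [4+2] benzannulation forms C4–C5 and C1–C6, loses methanol and the silyl group, and delivers the ring with OMe and OH already told apart. Hydride reduction and one hydrogenolysis then finish the target.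

Key step: step 5

Remark: the target has no stereocentre and no resolvable axis, so the compound as drawn is the only species required and no asymmetric step is needed; the central ring is numbered C1(OMe), C2(H), C3(OH), C4(CH2Ar), C5(CH2CH2Ph), C6(CH2Ar) throughout.

Step 1
Reactants: 1 3-[4-(benzyloxy)phenyl]propanoic acid
Product: 2 3-[4-(benzyloxy)phenyl]propanoyl chloride
Conditions: (COCl)2 (1.3 equiv), DMF (cat.), CH2Cl2, 0 °C → rt; evaporate, toluene chase, use crude
Reagents that add atoms: oxalyl chloride, O=C(Cl)C(=O)Cl
Why: DMF-catalysed acid chloride formation (Vilsmeier-type activation) runs under neutral, gas-evolving conditions that leave the aryl benzyl ether untouched and create no stereocentre.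

Step 2
Reactants: 2 3-[4-(benzyloxy)phenyl]propanoyl chloride; 3 1,1-dimethoxyethene
Product: 4 5-[4-(benzyloxy)phenyl]-1,1-dimethoxypent-1-en-3-one
Conditions: 2 added slowly to 3 (2.5 equiv), Et2O, 0 °C → 35 °C; evaporate; short plug of basic alumina
Reagents that add atoms: none
Why: C-acylation of a ketene acetal by an acid chloride: the nucleophilic CH2 of 3 attacks 2, the resulting dimethoxycarbenium ion loses its acidic α-proton, and surplus 3 absorbs the HCl as volatile methyl acetate and chloromethane, so the hydrolysis-prone push–pull enone 4 needs neither an amine base (no ketene from 2) nor an aqueous work-up.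

Step 3
Reactants: 4 5-[4-(benzyloxy)phenyl]-1,1-dimethoxypent-1-en-3-one
Product: 6 (3Z)-5-[4-(benzyloxy)phenyl]-1,1-dimethoxy-3-(trimethylsilyloxy)penta-1,3-diene, via sodium dienolate 5 (not isolated)
Conditions: NaHMDS (1.05 equiv), THF, −78 °C; TMSCl (1.2 equiv), −78 → 0 °C; pentane, filter under Ar, evaporate; use at once
Reagents that add atoms: chlorotrimethylsilane, C[Si](C)(C)Cl; sodium hexamethyldisilazide, C[Si](C)(C)[N-][Si](C)(C)C.[Na+] (sodium of 5 only)
Why: Hard enolisation and O-silylation (silyl enol ether formation): the C4 methylene is the only acidic site, so regiochemistry is fixed, and NaHMDS in THF favours the Z(O)-enolate, which sets the 3Z geometry that keeps CH2Ar on the outside of the s-cis diene and closes off the 1,5-hydrogen shift open to the 3E isomer.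

Step 4
Reactants: 7 4-(benzyloxy)benzoyl chloride; 8 4-phenyl-1-butyne
Product: 9 1-[4-(benzyloxy)phenyl]-5-phenylpent-2-yn-1-one
Conditions: PdCl2(PPh3)2 (2 mol%), CuI (4 mol%), Et3N (1.2 equiv), THF, rt
Reagents that add atoms: none
Why: Acyl Sonogashira coupling: oxidative addition of Pd(0) into the aroyl chloride, transmetallation from the copper acetylide of 8 and reductive elimination give the ynone directly at room temperature, and the near-stoichiometric amine keeps conjugate addition to the product at bay.

Step 5
Reactants: 6 (3Z)-5-[4-(benzyloxy)phenyl]-1,1-dimethoxy-3-(trimethylsilyloxy)penta-1,3-diene; 9 1-[4-(benzyloxy)phenyl]-5-phenylpent-2-yn-1-one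
Product: 12 {3-[4-(benzyloxy)benzyl]-4-hydroxy-6-methoxy-2-(2-phenylethyl)phenyl}[4-(benzyloxy)phenyl]methanone, via cyclohexadiene cycloadduct 10 (not isolated), via aryl trimethylsilyl ether 11 (not isolated)
Conditions: 6 (2 equiv), activated 4 Å MS, toluene, sealed tube, 120 °C; then 0.5 M HCl, THF, rt
Reagents that add atoms: none
Why: The three oxygen donors raise the HOMO of 6 and concentrate it at C4, while the aroyl group lowers the LUMO of 9 and concentrates it at the phenethyl-bearing alkyne carbon, so C4–C5 forms ahead of C1–C6 in a concerted but strongly asynchronous normal-demand Diels–Alder reaction (at the stepwise limit a vinylogous Mukaiyama–Michael addition followed by attack of the allenolate carbon on the dimethoxycarbenium carbon). The closest known reaction type is the cycloaddition of 1,1-dimethoxy-3-silyloxybuta-1,3-dienes with acetylenic esters and ketones, which gives resorcinol monomethyl ethers. The one new ring, the six-membered central carbocycle, closes in the [4+2] mode (formally 6-endo-trig at C1 if stepwise); 1,4-elimination of methanol across C1/C4 of 10 aromatises it to 11, and dilute acid removes the silyl group. The only stereocentre, C4 of 10, is transient, forms as a racemate and vanishes on aromatisation, so nothing needs controlling. The step needs regioselectivity, which the donor/acceptor matching secures by placing the aroyl group next to C1(OMe) and para to C3(OH); chemoselectivity for C≡C over C=O, which the absence of any Lewis acid secures; and differentiation of the two oxygens, secured because C1 keeps a methyl ether whereas C3 carries a hydrolysable silyl ether. The 3Z geometry of 6 keeps CH2Ar clear of the reacting face, and the sieves together with the excess diene take up the liberated methanol, which would otherwise protodesilylate 6.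

Step 6
Reactants: 12 {3-[4-(benzyloxy)benzyl]-4-hydroxy-6-methoxy-2-(2-phenylethyl)phenyl}[4-(benzyloxy)phenyl]methanone
Product: 13 (±)-2-[4-(benzyloxy)benzyl]-4-{[4-(benzyloxy)phenyl](hydroxy)methyl}-5-methoxy-3-(2-phenylethyl)phenol
Conditions: LiAlH4 (3 equiv), THF, 0 °C → reflux; aq. Rochelle salt work-up; use crude, no acidic silica
Reagents that add atoms: none
Why: Hydride reduction of a diaryl ketone with LiAlH4: the two ortho substituents twist the carbonyl out of conjugation with the central ring, so the aluminium phenoxide formed first deactivates it only weakly and the small hydride still reaches it, the benzyl and methyl ethers are inert, and the new carbinol stereocentre forms as a racemate that step 7 erases.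

Step 7
Reactants: 13 (±)-2-[4-(benzyloxy)benzyl]-4-{[4-(benzyloxy)phenyl](hydroxy)methyl}-5-methoxy-3-(2-phenylethyl)phenol
Product: 14 2,4-bis(4-hydroxybenzyl)-5-methoxy-3-(2-phenylethyl)phenol (IN1158)
Conditions: H2 (1–4 bar), 10% Pd/C, EtOH–AcOH (4:1), rt
Reagents that add atoms: none
Why: Catalytic hydrogenolysis over Pd/C cleaves all three benzylic C–O bonds in one operation, the two O-benzyl ethers as toluene and the doubly donor-stabilised benzhydrol (which ionises readily in acetic acid) to CH2, while the methyl ether, the Ar–CH2–Ar bonds and the phenol rings are untouched at room temperature, and leaving out mineral acid keeps any benzhydryl cation too short-lived for Friedel–Crafts attack on the neighbouring phenethyl ring.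

Compound list
1 | 3-[4-(benzyloxy)phenyl]propanoic acid | O=C(O)CCc1ccc(OCc2ccccc2)cc1 | starting material
2 | 3-[4-(benzyloxy)phenyl]propanoyl chloride | O=C(Cl)CCc1ccc(OCc2ccccc2)cc1 | intermediate
3 | 1,1-dimethoxyethene | C=C(OC)OC | starting material
4 | 5-[4-(benzyloxy)phenyl]-1,1-dimethoxypent-1-en-3-one | COC(OC)=CC(=O)CCc1ccc(OCc2ccccc2)cc1 | intermediate
5 | sodium (3Z)-5-[4-(benzyloxy)phenyl]-1,1-dimethoxypenta-1,3-dien-3-olate | COC(OC)=C/C([O-])=C/Cc1ccc(OCc2ccccc2)cc1.[Na+] | intermediate
6 | (3Z)-5-[4-(benzyloxy)phenyl]-1,1-dimethoxy-3-(trimethylsilyloxy)penta-1,3-diene | COC(OC)=C/C(O[Si](C)(C)C)=C/Cc1ccc(OCc2ccccc2)cc1 | intermediate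
7 | 4-(benzyloxy)benzoyl chloride | O=C(Cl)c1ccc(OCc2ccccc2)cc1 | starting material
8 | 4-phenyl-1-butyne | C#CCCc1ccccc1 | starting material
9 | 1-[4-(benzyloxy)phenyl]-5-phenylpent-2-yn-1-one | O=C(C#CCCc1ccccc1)c1ccc(OCc2ccccc2)cc1 | intermediate
10 | {3-[4-(benzyloxy)benzyl]-6,6-dimethoxy-2-(2-phenylethyl)-4-(trimethylsilyloxy)cyclohexa-1,4-dien-1-yl}[4-(benzyloxy)phenyl]methanone (racemic, transient) | COC1(OC)C=C(O[Si](C)(C)C)C(Cc2ccc(OCc3ccccc3)cc2)C(CCc2ccccc2)=C1C(=O)c1ccc(OCc2ccccc2)cc1 | intermediate
11 | {3-[4-(benzyloxy)benzyl]-6-methoxy-2-(2-phenylethyl)-4-(trimethylsilyloxy)phenyl}[4-(benzyloxy)phenyl]methanone | COc1cc(O[Si](C)(C)C)c(Cc2ccc(OCc3ccccc3)cc2)c(CCc2ccccc2)c1C(=O)c1ccc(OCc2ccccc2)cc1 | intermediate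
12 | {3-[4-(benzyloxy)benzyl]-4-hydroxy-6-methoxy-2-(2-phenylethyl)phenyl}[4-(benzyloxy)phenyl]methanone | COc1cc(O)c(Cc2ccc(OCc3ccccc3)cc2)c(CCc2ccccc2)c1C(=O)c1ccc(OCc2ccccc2)cc1 | intermediate
13 | (±)-2-[4-(benzyloxy)benzyl]-4-{[4-(benzyloxy)phenyl](hydroxy)methyl}-5-methoxy-3-(2-phenylethyl)phenol (racemic) | COc1cc(O)c(Cc2ccc(OCc3ccccc3)cc2)c(CCc2ccccc2)c1C(O)c1ccc(OCc2ccccc2)cc1 | intermediate
14 | 2,4-bis(4-hydroxybenzyl)-5-methoxy-3-(2-phenylethyl)phenol (IN1158, achiral) | COc1cc(O)c(Cc2ccc(O)cc2)c(CCc2ccccc2)c1Cc1ccc(O)cc1 | target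

Total step count: 7. Longest linear sequence: 6 (steps 1, 2, 3, 5, 6, 7); step 4 is a one-step convergent branch.

Steps most likely to fail

Risk 1, step 5. The cycloaddition may be outrun by thermal decay and methanolysis of the diene. Both bond-forming termini are substituted, and the para-alkoxy group tempers the activating power of the aroyl carbonyl. The reaction may also stall after the first bond, with silyl transfer to the allenolate oxygen instead of ring closure.

The fallback keeps the ring construction but brings in the aryl part of the C6 arm afterwards. It sets out from 8 and uses 6.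
- Deprotonation of 8 with n-BuLi (THF, −78 °C) gives lithium 4-phenylbut-1-yn-1-ide F1, which DMF formylates to 5-phenylpent-2-ynal F2. This dienophile is smaller and much more electron-poor than 9.
- Heating F2 with 6 as in step 5 should give the cyclohexadiene carbaldehyde F3 and, by loss of methanol, the aryl silyl ether F4.
- Dilute acid then releases 3-[4-(benzyloxy)benzyl]-4-hydroxy-6-methoxy-2-(2-phenylethyl)benzaldehyde F5.
- Grignard addition of excess 4-(benzyloxy)phenylmagnesium bromide F6 follows; it is made from commercial 1-(benzyloxy)-4-bromobenzene and Mg, and one equivalent is spent on the phenol. This comes back to the route at 13, so that 9, 12 and step 6 are bypassed.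

Risk 2, step 2. The acylated dimethoxycarbenium chloride ion pair may collapse by chloride attack on a methyl group instead of losing its proton. The enolisable acid chloride may drift into ketene chemistry. The heavy, non-distillable product may also hydrolyse during purification.

The fallback moves the acylation to the smallest, long-established case and attaches the arm by alkylation. It sets out from 3.
- Acetyl chloride and 3 under the conditions of step 2 give 4,4-dimethoxybut-3-en-2-one F7, which can be distilled free of by-products.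
- NaHMDS (THF, −78 °C) forms its α′-enolate, sodium 4,4-dimethoxybuta-1,3-dien-2-olate F8.
- Commercial 4-(benzyloxy)benzyl bromide alkylates F8 in the manner of a Stork–Danheiser α′-alkylation of a vinylogous ester, coming back at 4. Compounds 1 and 2 are then not needed.

Risk 3, step 6. Deprotonation of the phenol para to the carbonyl may feed enough electron density into an already shielded ketone for hydride delivery to stall.

The fallback removes the phenoxide instead of forcing the reduction. It sets out from 12.
- BnBr and K2CO3 in DMF give the tribenzyl ketone {4-(benzyloxy)-3-[4-(benzyloxy)benzyl]-6-methoxy-2-(2-phenylethyl)phenyl}[4-(benzyloxy)phenyl]methanone F9.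
- LiAlH4 reduces F9 to the racemic tribenzyl carbinol F10.
- The hydrogenolysis conditions of step 7 then cleave three benzyl ethers and the benzhydrylic C–O bond together, coming back at 14 at the cost of one extra step.

Further compounds
F1 | step 5 | lithium 4-phenylbut-1-yn-1-ide | [Li]C#CCCc1ccccc1
F2 | step 5 | 5-phenylpent-2-ynal | O=CC#CCCc1ccccc1
F3 | step 5 | 3-[4-(benzyloxy)benzyl]-6,6-dimethoxy-2-(2-phenylethyl)-4-(trimethylsilyloxy)cyclohexa-1,4-diene-1-carbaldehyde (racemic, transient) | COC1(OC)C=C(O[Si](C)(C)C)C(Cc2ccc(OCc3ccccc3)cc2)C(CCc2ccccc2)=C1C=O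
F4 | step 5 | 3-[4-(benzyloxy)benzyl]-6-methoxy-2-(2-phenylethyl)-4-(trimethylsilyloxy)benzaldehyde | COc1cc(O[Si](C)(C)C)c(Cc2ccc(OCc3ccccc3)cc2)c(CCc2ccccc2)c1C=O
F5 | step 5 | 3-[4-(benzyloxy)benzyl]-4-hydroxy-6-methoxy-2-(2-phenylethyl)benzaldehyde | COc1cc(O)c(Cc2ccc(OCc3ccccc3)cc2)c(CCc2ccccc2)c1C=O
F6 | step 5 | 4-(benzyloxy)phenylmagnesium bromide | Br[Mg]c1ccc(OCc2ccccc2)cc1
F7 | step 2 | 4,4-dimethoxybut-3-en-2-one | CC(=O)C=C(OC)OC
F8 | step 2 | sodium 4,4-dimethoxybuta-1,3-dien-2-olate | C=C([O-])C=C(OC)OC.[Na+]
F9 | step 6 | {4-(benzyloxy)-3-[4-(benzyloxy)benzyl]-6-methoxy-2-(2-phenylethyl)phenyl}[4-(benzyloxy)phenyl]methanone | COc1cc(OCc2ccccc2)c(Cc2ccc(OCc3ccccc3)cc2)c(CCc2ccccc2)c1C(=O)c1ccc(OCc2ccccc2)cc1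
F10 | step 6 | {4-(benzyloxy)-3-[4-(benzyloxy)benzyl]-6-methoxy-2-(2-phenylethyl)phenyl}[4-(benzyloxy)phenyl]methanol (racemic) | COc1cc(OCc2ccccc2)c(Cc2ccc(OCc3ccccc3)cc2)c(CCc2ccccc2)c1C(O)c1ccc(OCc2ccccc2)cc1
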